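Atoms carry the azulene numbers of the target throughout: C1 (carbinol, isopropyl), C2, C3 (acetoxy), C3a (quaternary, methyl), C4 (allylic acetoxy), C5=C6 (methyl on C6), C7, C8 (veratroyloxy), C8a (fusion CH). β is the face of the C8a hydrogen. TBSO = tert-butyldimethylsilyloxy.

## Analysis of the target

Target 30 is a hydroazulene: a cyclopentane (C1, C2, C3, C3a, C8a) fused along C3a–C8a to a cycloheptene (C4–C8) whose only alkene, C5=C6, carries a methyl group on C6. It has six stereocentres: the tertiary carbinol C1 (hydroxyl and isopropyl), the acetoxy carbon C3, the quaternary methyl-bearing C3a, the allylic acetoxy carbon C4, the veratroyloxy carbon C8 and the fusion methine C8a. The fusion is trans; the C3a methyl and the C1 hydroxyl lie on the α face, and the three acyloxy groups, the isopropyl group and the C8a hydrogen on the β face, so the C3 and C4 oxygens form a syn-1,3-diol across the quaternary carbon. Sensitive points are the C4 acetate, which is allylic to a trisubstituted alkene and ionises easily, and the tertiary alcohol, which must stay free while three secondary oxygens receive two different acyl groups. The synthesis is hard because C3a is quaternary and flanked by three stereogenic carbons (C3, C4, C8a), and because the C8a hydrogen and the C8 oxygen must both end on the more crowded β face. The strategy rests on one connection: the carbinol carbon C1 of the five-membered ring is bonded to the fusion carbon C8a. A ketone carbon (C1) and a ring alkenyl carbon (C8a) are both electrophilic in their natural precursors, so they can be joined reductively once the alkenyl carbon has been made nucleophilic by metal insertion.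

## Retrosynthetic reasoning

30 to 29. The two acetyl C–O bonds at C3 and C4 are cut first. Triol 29 differs at these two secondary hydroxyls from the tertiary C1 hydroxyl by reactivity alone. Putting the acetates on last keeps the ionisable allylic C4 acetate out of every metal-mediated, basic and acidic step.

29 to 28 to 26 and 27. The C3 and C4 oxygens are carried as silyl ethers (28), and the aryl ester bond at C8 is cut to diol 26 and acid chloride 27. In 26 the C8 hydroxyl is the only one that can be acylated, so the veratrate needs no further differentiation.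

26 to 25 to 24. The C8 carbinol is traced to ketone 25. The alcohol that the alkene functionalisation delivers (24) has its C8 oxygen on the α face, the wrong one. Oxidation and hydroxyl-directed reduction invert it, using the C1 hydroxyl already in place as the control element.

24 to 23 to 22. The C8–O and C8a–H bonds are cut back to the C8=C8a alkene of 22. The tertiary allylic hydroxyl at C1 distinguishes this alkene from C5=C6 in a directed epoxidation. Homolytic opening of epoxide 23 puts the radical on the fully substituted C8a, so oxygen stays on C8 and hydrogen arrives at C8a. The forward steps have to deliver that hydrogen to the β face.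

22 to 20 (key disconnection). The C1–C8a bond is cut. It is the only ring bond that joins a carbinol carbon to a carbon that can be an alkenyl metal. Cutting it leaves a monocyclic cycloheptadiene 20 whose three stereocentres (C3, C3a, C4) can all be set on an open chain. The forward reaction must turn the alkenyl iodide into a nucleophile in the presence of the ketone, add it to a hindered isopropyl ketone, and choose one ketone face.

20 to 19 to 17. The C1 ketone is masked as the dioxolane in 19 so that it survives hydrazone formation. The alkenyl iodide is traced through hydrazone 18 to ring ketone 17. Because C3a is quaternary, the alkene can form only toward C8, so the iodide is regiodefined.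

17 to 16 to 15. After removal of the silyl groups the C5=C6 bond is cut by ring-closing metathesis to diene 15. This alkene is remote from all stereocentres, and a methallyl unit brings in the C6 methyl group, so no separate methylation or dehydrogenation of a preformed ring is needed.

15 to 12 and 14. The bond between the C8a carbonyl carbon and C8 is cut to Weinreb amide 12 and Grignard reagent 14, made from bromide 13. The amide stops the addition at the ketone stage.

12 to 11 to 10. The C3 carbinol is traced to ketone 10 and a chelation-controlled hydride reduction. In the six-membered chelate through the C4 oxygen an external nucleophile reaches C3 from the face away from the axial carbonyl substituent on C3a. A carbon nucleophile adding to a C3 aldehyde would therefore give the anti diol, whereas hydride adding to a C3 ketone gives the required syn diol. For this reason C3 enters as a ketone.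

10 to 8 and 3. The C3–C3a bond is cut. Acylation of dianion 9, formed from hydroxy ester 8, by Weinreb amide 3 creates the quaternary centre under control of the C4 alkoxide. The same step brings in the whole side chain with the C1 ketone already masked.

8 to 7 to 4 and 5; 3 to 2 to 1. The C3a–C4 bond is cut to imide 4 and acrolein 5; an auxiliary-controlled aldol reaction sets the absolute configuration at C4, from which all other centres follow. Amide 3 comes from keto ester 1 through ketal ester 2.

## Alternatives that were turned down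

Alternative 1: The bond between the two fusion carbons, C3a–C8a, would be made across a ten-membered ring. Ph3PAuNTf2, a monovalent gold catalyst, would activate the ring alkyne of enynedione A2, and the enol carbon of its 2-methyl-1,3-diketone would add to the alkyne carbon next to the carbinol (Conia-ene reaction), giving hydroazulenedione A1.
- For: one step closes both rings and creates the quaternary C3a. On ring-forming economy it is stronger than the chosen route.
- Against: A2 is a strained ten-membered ring holding an alkyne and a Z-trisubstituted alkene, so its macrocyclisation is a problem of its own. Only the remote C1 centre can steer the new quaternary centre, across the ring. The 5-exo closure competes with the 6-endo mode.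
- Against: A1 still has the C8=C8a alkene, so the same late hydration is needed, and in addition two ketones at C3 and C4 must be reduced syn.
- In its place the chosen route offers C3, C3a and C4 set by chelation-controlled open-chain reactions before any ring exists.

Alternative 2: The carbon C5 would be inserted into a six-membered ring. The tetrasubstituted trimethylsilyl enol ether A4 of a trans-fused hydrindanone would be cyclopropanated with Et2Zn/CH2I2 and opened with FeCl3 and then NaOAc, giving ring-expanded enone A3.
- For: the trans fusion, the C8 ester and C1 are settled on a hydrindane, where facial control is well understood. The expansion is regiodefined by the enol ether and delivers the C6 methyl and the C4 carbonyl directly. On the end game it is stronger than the chosen route, which must hydrate a fusion alkene late.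
- Against: the enol ether must be formed toward the methyl-bearing carbon next to the quaternary centre, and cyclopropanation of so hindered an alkene is slow. FeCl3 is an oxidant toward the electron-rich veratrate and a Lewis acid toward the tertiary silyl ether.
- Against: the hydrindanone behind A4 already holds five stereocentres, including the quaternary carbon and the tertiary carbinol, so the stereochemical work is moved rather than removed.
- The chosen route is shorter to its key intermediate and builds its stereocentres from one aldol adduct.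

Alternative 3: The bonds C8–C8a and C6–C7 would be formed in a (5+2) cycloaddition. [Rh(CO)2Cl]2 would open the siloxy vinylcyclopropane A6 at the bond to its cyclopropane CH and insert ethynyltrimethylsilane A7, giving cycloheptadiene A5.
- For: it is convergent and mild, siloxy vinylcyclopropanes are good (5+2) partners, and the enol ether at C4 and the vinylsilane at C8 are useful handles. On convergence it is stronger than the chosen route.
- Against: the cyclopropane fusion forces the C8a hydrogen cis to the C3a methyl, so A5 is cis-fused, and C8a has no neighbouring carbonyl through which it could be epimerised.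
- Against: the alkenes sit at C4=C5 and C7=C8 with C6 saturated and must be moved to C5=C6; the vinylsilane must become a β-oxygen; and A6 with its four stereocentres is itself a demanding target.
- The chosen route fits the trans fusion by design, since the C8a hydrogen is introduced after ring closure.

Key step: step 13

Remark: the C4 oxygen is carried as a silyl ether, not as the acetate, through the ring closure, because hydrazine would cleave an acetate and zerovalent nickel could ionise an allylic one; both acetates are installed in the last step.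

Step 1
Reactants: 1 methyl 4-methyl-3-oxopentanoate
Product: 2 methyl 2-(2-isopropyl-1,3-dioxolan-2-yl)acetate
Conditions: ethylene glycol, p-TsOH·H2O (cat.), toluene, reflux, Dean–Stark
Reagents that add atoms: ethylene glycol, OCCO
Why: Acid-catalysed ketalisation with azeotropic removal of water; only the ketone carbonyl ketalises, and the dioxolane keeps the future C1 ketone inert to enolates, hydride, Grignard reagents and hydrazine until step 12.

Step 2
Reactants: 2 methyl 2-(2-isopropyl-1,3-dioxolan-2-yl)acetate
Product: 3 N-methoxy-N-methyl-2-(2-isopropyl-1,3-dioxolan-2-yl)acetamide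
Conditions: MeNH(OMe)·HCl, i-PrMgCl, THF, −20 → 0 °C
Reagents that add atoms: N,O-dimethylhydroxylamine hydrochloride, CNOC.Cl
Why: Weinreb amide synthesis by aminolysis of the methyl ester with the chloromagnesium amide; the amide will later acylate a carbon nucleophile once and stop at the chelated tetrahedral intermediate.

Step 3
Reactants: 4 (S)-4-benzyl-3-propionyloxazolidin-2-one; 5 acrolein
Product: 7 (4S)-4-benzyl-3-[(2S,3R)-3-hydroxy-2-methylpent-4-enoyl]oxazolidin-2-one, via dibutylboron Z-enolate 6 (not isolated)
Conditions: Bu2BOTf, i-Pr2NEt, CH2Cl2, −78 → 0 °C; 5, −78 → 0 °C; H2O2, MeOH, pH 7 buffer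
Reagents that add atoms: none
Why: Evans syn aldol reaction; the Z-boron enolate adds to acrolein through a Zimmerman–Traxler chair in which the benzyl group of the auxiliary blocks one enolate face, setting the (3R) carbinol (future C4); the (2S) methyl centre is planarised again in step 5.

Step 4
Reactants: 7 (4S)-4-benzyl-3-[(2S,3R)-3-hydroxy-2-methylpent-4-enoyl]oxazolidin-2-one
Product: 8 methyl (2S,3R)-3-hydroxy-2-methylpent-4-enoate
Conditions: NaOMe (cat.), MeOH, 0 °C
Reagents that add atoms: methanol, CO
Why: Methoxide-catalysed transesterification releases the auxiliary; low temperature and short time should avoid retro-aldol cleavage, and epimerisation at C2 would be without consequence.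

Step 5
Reactants: 8 methyl (2S,3R)-3-hydroxy-2-methylpent-4-enoate; 3 N-methoxy-N-methyl-2-(2-isopropyl-1,3-dioxolan-2-yl)acetamide
Product: 10 methyl (2S,3R)-3-hydroxy-2-[2-(2-isopropyl-1,3-dioxolan-2-yl)acetyl]-2-methylpent-4-enoate, via dilithium alkoxide enolate 9 (not isolated)
Conditions: LDA (2.2 equiv), THF, −78 → −20 °C; 3, −78 → 0 °C; aq. NH4Cl
Reagents that add atoms: none
Why: Crossed Claisen acylation of a lithium ester enolate by a Weinreb amide, run on the Fráter–Seebach dianion; in the lithium chelate the electrophile enters the enolate face anti to the vinyl group on the alkoxide carbon, which should give the quaternary centre (future C3a) as (2S). The addition stops at the tetrahedral intermediate, and the amide α-protons are too weakly acidic for proton transfer to compete.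

Step 6
Reactants: 10 methyl (2S,3R)-3-hydroxy-2-[2-(2-isopropyl-1,3-dioxolan-2-yl)acetyl]-2-methylpent-4-enoate
Product: 11 methyl (2R,3R)-3-hydroxy-2-[(1S)-1-hydroxy-2-(2-isopropyl-1,3-dioxolan-2-yl)ethyl]-2-methylpent-4-enoate
Conditions: Et2BOMe, THF/MeOH (4:1), −78 °C; NaBH4; AcOH; MeOH azeotrope
Reagents that add atoms: none
Why: Narasaka–Prasad reduction; Et2BOMe ties the C4 hydroxyl and the ketone into a six-membered boron chelate, and NaBH4 attacks axially from the face opposite the axial ester group on C3a, giving the syn-1,3-diol with the new (S) centre (future C3). The ester and the dioxolane are inert.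

Step 7
Reactants: 11 methyl (2R,3R)-3-hydroxy-2-[(1S)-1-hydroxy-2-(2-isopropyl-1,3-dioxolan-2-yl)ethyl]-2-methylpent-4-enoate
Product: 12 (2R,3R)-3-hydroxy-2-[(1S)-1-hydroxy-2-(2-isopropyl-1,3-dioxolan-2-yl)ethyl]-N-methoxy-N,2-dimethylpent-4-enamide
Conditions: MeNH(OMe)·HCl, i-PrMgCl (excess), THF, −20 → 0 °C
Reagents that add atoms: N,O-dimethylhydroxylamine hydrochloride, CNOC.Cl
Why: Weinreb amide synthesis on the hindered ester, assisted by the two neighbouring magnesium alkoxides; the hydroxyls need no protection because the reagent only deprotonates them.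

Step 8
Reactants: 12 (2R,3R)-3-hydroxy-2-[(1S)-1-hydroxy-2-(2-isopropyl-1,3-dioxolan-2-yl)ethyl]-N-methoxy-N,2-dimethylpent-4-enamide; 13 4-bromo-2-methylbut-1-ene
Product: 15 (6R,7R)-7-hydroxy-6-[(1S)-1-hydroxy-2-(2-isopropyl-1,3-dioxolan-2-yl)ethyl]-2,6-dimethylnona-1,8-dien-5-one, via Grignard reagent 14 (not isolated)
Conditions: 13, Mg, THF, rt; then 12, THF, 0 °C → rt; aq. NH4Cl
Reagents that add atoms: none
Why: Grignard addition to a Weinreb amide; the chelated tetrahedral intermediate survives until work-up, so the ketone is released only on quenching and neither over-addition nor retro-aldol cleavage of a β-alkoxy ketone can occur in the flask.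

Step 9
Reactants: 15 (6R,7R)-7-hydroxy-6-[(1S)-1-hydroxy-2-(2-isopropyl-1,3-dioxolan-2-yl)ethyl]-2,6-dimethylnona-1,8-dien-5-one
Product: 16 (2R,3R)-3-hydroxy-2-[(1S)-1-hydroxy-2-(2-isopropyl-1,3-dioxolan-2-yl)ethyl]-2,5-dimethylcyclohept-4-en-1-one
Conditions: second-generation Grubbs catalyst (5 mol %), CH2Cl2 (5 mM), 40 °C
Reagents that add atoms: none
Why: Ring-closing metathesis between the vinyl and the 1,1-disubstituted alkene closes the seven-membered ring and forms the trisubstituted C5=C6 alkene; the quaternary carbon favours the cyclising conformer and the free allylic hydroxyl is tolerated.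

Step 10
Reactants: 16 (2R,3R)-3-hydroxy-2-[(1S)-1-hydroxy-2-(2-isopropyl-1,3-dioxolan-2-yl)ethyl]-2,5-dimethylcyclohept-4-en-1-one
Product: 17 (2R,3R)-3-(TBSO)-2-[(1S)-1-(TBSO)-2-(2-isopropyl-1,3-dioxolan-2-yl)ethyl]-2,5-dimethylcyclohept-4-en-1-one
Conditions: TBSOTf, 2,6-lutidine, CH2Cl2, −78 → 0 °C
Reagents that add atoms: tert-butyldimethylsilyl triflate, CC(C)(C)[Si](C)(C)OS(=O)(=O)C(F)(F)F
Why: Silylation of both hindered secondary alcohols with a silyl triflate; it removes the retro-aldol pathway of the β-hydroxy ketone before the hydrazine step, prevents iodoetherification onto C5=C6 in step 11, and supplies the non-coordinating ethers needed in step 13.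

Step 11
Reactants: 17 (2R,3R)-3-(TBSO)-2-[(1S)-1-(TBSO)-2-(2-isopropyl-1,3-dioxolan-2-yl)ethyl]-2,5-dimethylcyclohept-4-en-1-one
Product: 19 (6R,7R)-6-(TBSO)-7-[(1S)-1-(TBSO)-2-(2-isopropyl-1,3-dioxolan-2-yl)ethyl]-1-iodo-4,7-dimethylcyclohepta-1,4-diene, via hydrazone 18 (not isolated)
Conditions: N2H4·H2O, Et3N, EtOH, 80 °C; then I2, TMG, THF, 0 °C
Reagents that add atoms: iodine, II
Why: Barton vinyl iodide synthesis; the hydrazone is oxidised by iodine in the presence of the guanidine base and loses nitrogen and a proton. Because C3a is quaternary the alkene can form only toward C8, so the iodide is regiodefined; silyl ethers and dioxolane are stable to both stages.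

Step 12
Reactants: 19 (6R,7R)-6-(TBSO)-7-[(1S)-1-(TBSO)-2-(2-isopropyl-1,3-dioxolan-2-yl)ethyl]-1-iodo-4,7-dimethylcyclohepta-1,4-diene
Product: 20 (5S)-5-(TBSO)-5-[(1R,7R)-7-(TBSO)-2-iodo-1,5-dimethylcyclohepta-2,5-dien-1-yl]-2-methylpentan-3-one
Conditions: PPTS, acetone/H2O (10:1), 55 °C
Reagents that add atoms: water, O
Why: Mild acid-catalysed hydrolysis of the dioxolane releases the isopropyl ketone; secondary silyl ethers, the alkenyl iodide and the skipped diene tolerate PPTS, and the β-silyloxy ketone never meets base.

Step 13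
Reactants: 20 (5S)-5-(TBSO)-5-[(1R,7R)-7-(TBSO)-2-iodo-1,5-dimethylcyclohepta-2,5-dien-1-yl]-2-methylpentan-3-one
Product: 22 (1R,3S,3aR,4R)-3,4-bis(TBSO)-1-isopropyl-3a,6-dimethyl-1,2,3,3a,4,7-hexahydroazulen-1-ol, via alkenylchromium dichloride 21 (not isolated)
Conditions: CrCl2 (8 equiv), NiCl2 (2 mol %), DMF, rt, 10 mM
Reagents that add atoms: none
Why: Divalent chromium reduces NiCl2 to zerovalent nickel, which inserts into the C–I bond; transmetalation to trivalent chromium gives the alkenylchromium species, which adds to the tethered ketone (Nozaki–Hiyama–Kishi reaction). The closest known reaction type is the intramolecular chromium/nickel-mediated addition of an alkenyl iodide to a ketone to give a cyclic tertiary allylic alcohol. The five-membered ring closes in the 5-exo-trig mode, C8a attacking the carbonyl carbon C1 with the C=O bond outside the forming ring. The new stereocentre C1 is controlled by the C3 silyloxy centre: in the half-chair transition state the bulky silyloxy group and the isopropyl group should both sit pseudo-equatorial (1,3-cis), which places the carbonyl oxygen pseudo-axial on the α face, anti to the C3–O dipole. The step needs facial selectivity at the ketone; the acyclic, non-coordinating silyl ethers are expected to secure it, because they neither draw chromium to the β face by chelation nor lock the C3a methyl over the α face of C8a, as a cyclic diol acetal would. It also needs chemoselectivity: the alkenylchromium is non-basic, so the β-silyloxy ketone is neither enolised nor eliminated, and no allylic ester is present for zerovalent nickel. The position of the new bond is fixed by the iodide.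

Step 14
Reactants: 22 (1R,3S,3aR,4R)-3,4-bis(TBSO)-1-isopropyl-3a,6-dimethyl-1,2,3,3a,4,7-hexahydroazulen-1-ol
Product: 23 (1R,3S,3aR,4R,8R,8aS)-3,4-bis(TBSO)-8,8a-epoxy-1-isopropyl-3a,6-dimethyl-1,2,3,3a,4,7,8,8a-octahydroazulen-1-ol
Conditions: VO(acac)2 (5 mol %), t-BuOOH, CH2Cl2, 0 °C → rt
Reagents that add atoms: tert-butyl hydroperoxide, CC(C)(C)OO
Why: Hydroxyl-directed epoxidation; the tertiary C1 alkoxide binds vanadium together with the hydroperoxide and delivers oxygen to the adjacent C8=C8a alkene on its own (α) face. The C5=C6 alkene has no free allylic hydroxyl and should be left alone.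

Step 15
Reactants: 23 (1R,3S,3aR,4R,8R,8aS)-3,4-bis(TBSO)-8,8a-epoxy-1-isopropyl-3a,6-dimethyl-1,2,3,3a,4,7,8,8a-octahydroazulen-1-ol
Product: 24 (1R,3S,3aR,4R,8R,8aS)-3,4-bis(TBSO)-1-isopropyl-3a,6-dimethyl-1,2,3,3a,4,7,8,8a-octahydroazulene-1,8-diol
Conditions: Cp2TiCl2, Zn, THF, rt; then 23, 1,4-cyclohexadiene, THF, rt; aq. NaH2PO4
Reagents that add atoms: none
Why: Nugent–RajanBabu reductive epoxide opening, the known route from 2,3-epoxy alcohols to 1,3-diols; electron transfer from trivalent titanium cleaves the C8a–O bond to the tertiary radical and leaves oxygen on C8. The titanium alkoxide, held on the α face next to the C1 hydroxyl, should make 1,4-cyclohexadiene deliver hydrogen to C8a from the β face, giving the trans fusion.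

Step 16
Reactants: 24 (1R,3S,3aR,4R,8R,8aS)-3,4-bis(TBSO)-1-isopropyl-3a,6-dimethyl-1,2,3,3a,4,7,8,8a-octahydroazulene-1,8-diol
Product: 25 (1R,3S,3aR,4R,8aR)-3,4-bis(TBSO)-1-hydroxy-1-isopropyl-3a,6-dimethyl-2,3,3a,4,7,8a-hexahydroazulen-8(1H)-one
Conditions: Dess–Martin periodinane, NaHCO3, CH2Cl2, 0 °C → rt
Reagents that add atoms: none
Why: Dess–Martin oxidation of the secondary C8 alcohol under buffered, non-basic conditions; the tertiary alcohol cannot be oxidised, and without base neither epimerisation at C8a nor retro-aldol opening is expected.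

Step 17
Reactants: 25 (1R,3S,3aR,4R,8aR)-3,4-bis(TBSO)-1-hydroxy-1-isopropyl-3a,6-dimethyl-2,3,3a,4,7,8a-hexahydroazulen-8(1H)-one
Product: 26 (1R,3S,3aR,4R,8S,8aS)-3,4-bis(TBSO)-1-isopropyl-3a,6-dimethyl-1,2,3,3a,4,7,8,8a-octahydroazulene-1,8-diol
Conditions: Me4NBH(OAc)3, AcOH/MeCN (1:1), −25 °C
Reagents that add atoms: none
Why: Evans–Saksena reduction; the C1 hydroxyl exchanges an acetate on boron and the bound hydride is delivered to the α face of the C8 carbonyl, which should give the 1,3-anti diol with the C8 hydroxyl on the β face.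

Step 18
Reactants: 26 (1R,3S,3aR,4R,8S,8aS)-3,4-bis(TBSO)-1-isopropyl-3a,6-dimethyl-1,2,3,3a,4,7,8,8a-octahydroazulene-1,8-diol; 27 3,4-dimethoxybenzoyl chloride
Product: 28 (1R,3S,3aR,4R,8S,8aS)-3,4-bis(TBSO)-1-hydroxy-1-isopropyl-3a,6-dimethyl-1,2,3,3a,4,7,8,8a-octahydroazulen-8-yl 3,4-dimethoxybenzoate
Conditions: Et3N, DMAP, CH2Cl2, 0 °C → rt
Reagents that add atoms: none
Why: DMAP-catalysed acylation; only the secondary C8 hydroxyl should react, the tertiary C1 hydroxyl being too hindered, so the veratrate is placed without a protecting group.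

Step 19
Reactants: 28 (1R,3S,3aR,4R,8S,8aS)-3,4-bis(TBSO)-1-hydroxy-1-isopropyl-3a,6-dimethyl-1,2,3,3a,4,7,8,8a-octahydroazulen-8-yl 3,4-dimethoxybenzoate
Product: 29 (1R,3S,3aR,4R,8S,8aS)-1,3,4-trihydroxy-1-isopropyl-3a,6-dimethyl-1,2,3,3a,4,7,8,8a-octahydroazulen-8-yl 3,4-dimethoxybenzoate
Conditions: HF·pyridine, pyridine, THF, 0 → 40 °C
Reagents that add atoms: none
Why: Fluoride cleavage of both secondary silyl ethers under buffered conditions that should leave the aryl ester, the tertiary alcohol and the allylic C4–O bond intact.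

Step 20
Reactants: 29 (1R,3S,3aR,4R,8S,8aS)-1,3,4-trihydroxy-1-isopropyl-3a,6-dimethyl-1,2,3,3a,4,7,8,8a-octahydroazulen-8-yl 3,4-dimethoxybenzoate
Product: 30 (1R,3S,3aR,4R,8S,8aS)-3,4-diacetoxy-1-hydroxy-1-isopropyl-3a,6-dimethyl-1,2,3,3a,4,7,8,8a-octahydroazulen-8-yl 3,4-dimethoxybenzoate (CNP0320758.1)
Conditions: Ac2O, DMAP (cat.), pyridine, CH2Cl2, rt
Reagents that add atoms: acetic anhydride, CC(=O)OC(C)=O
Why: Acetylation of the two secondary alcohols at C3 and C4; with limited reagent and time the tertiary C1 alcohol should stay free, giving the target.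

## Compound list

1 | methyl 4-methyl-3-oxopentanoate | COC(=O)CC(=O)C(C)C | starting material
2 | methyl 2-(2-isopropyl-1,3-dioxolan-2-yl)acetate | COC(=O)CC1(C(C)C)OCCO1 | intermediate
3 | N-methoxy-N-methyl-2-(2-isopropyl-1,3-dioxolan-2-yl)acetamide | CON(C)C(=O)CC1(C(C)C)OCCO1 | intermediate
4 | (S)-4-benzyl-3-propionyloxazolidin-2-one | CCC(=O)N1[C@@H](Cc2ccccc2)COC1=O | starting material
5 | acrolein | C=CC=O | starting material
6 | dibutylboron Z-enolate of 4 | C/C=C(\OB(CCCC)CCCC)N1[C@@H](Cc2ccccc2)COC1=O | intermediate
7 | (4S)-4-benzyl-3-[(2S,3R)-3-hydroxy-2-methylpent-4-enoyl]oxazolidin-2-one | C=C[C@@H](O)[C@H](C)C(=O)N1[C@@H](Cc2ccccc2)COC1=O | intermediate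
8 | methyl (2S,3R)-3-hydroxy-2-methylpent-4-enoate | C=C[C@@H](O)[C@H](C)C(=O)OC | intermediate
9 | dilithium alkoxide enolate of 8 | C=C[C@@H](O[Li])/C(C)=C(\O[Li])OC | intermediate
10 | methyl (2S,3R)-3-hydroxy-2-[2-(2-isopropyl-1,3-dioxolan-2-yl)acetyl]-2-methylpent-4-enoate | C=C[C@@H](O)[C@@](C(=O)OC)(C)C(=O)CC1(C(C)C)OCCO1 | intermediate
11 | methyl (2R,3R)-3-hydroxy-2-[(1S)-1-hydroxy-2-(2-isopropyl-1,3-dioxolan-2-yl)ethyl]-2-methylpent-4-enoate | C=C[C@@H](O)[C@@](C(=O)OC)(C)[C@@H](O)CC1(C(C)C)OCCO1 | intermediate
12 | (2R,3R)-3-hydroxy-2-[(1S)-1-hydroxy-2-(2-isopropyl-1,3-dioxolan-2-yl)ethyl]-N-methoxy-N,2-dimethylpent-4-enamide | C=C[C@@H](O)[C@@](C(=O)N(C)OC)(C)[C@@H](O)CC1(C(C)C)OCCO1 | intermediate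
13 | 4-bromo-2-methylbut-1-ene | C=C(C)CCBr | starting material
14 | (3-methylbut-3-en-1-yl)magnesium bromide | C=C(C)CC[Mg]Br | intermediate
15 | (6R,7R)-7-hydroxy-6-[(1S)-1-hydroxy-2-(2-isopropyl-1,3-dioxolan-2-yl)ethyl]-2,6-dimethylnona-1,8-dien-5-one | C=C[C@@H](O)[C@@](C(=O)CCC(C)=C)(C)[C@@H](O)CC1(C(C)C)OCCO1 | intermediate
16 | (2R,3R)-3-hydroxy-2-[(1S)-1-hydroxy-2-(2-isopropyl-1,3-dioxolan-2-yl)ethyl]-2,5-dimethylcyclohept-4-en-1-one | O=C1CCC(C)=C[C@@H](O)[C@@]1(C)[C@@H](O)CC2(C(C)C)OCCO2 | intermediate
17 | (2R,3R)-3-(tert-butyldimethylsilyloxy)-2-[(1S)-1-(tert-butyldimethylsilyloxy)-2-(2-isopropyl-1,3-dioxolan-2-yl)ethyl]-2,5-dimethylcyclohept-4-en-1-one | O=C1CCC(C)=C[C@@H](O[Si](C)(C)C(C)(C)C)[C@@]1(C)[C@@H](O[Si](C)(C)C(C)(C)C)CC2(C(C)C)OCCO2 | intermediate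
18 | hydrazone of 17 (NH2 anti to C3a) | N/N=C1/[C@](C)([C@@H](O[Si](C)(C)C(C)(C)C)CC2(C(C)C)OCCO2)[C@H](O[Si](C)(C)C(C)(C)C)C=C(C)CC1 | intermediate
19 | (6R,7R)-6-(tert-butyldimethylsilyloxy)-7-[(1S)-1-(tert-butyldimethylsilyloxy)-2-(2-isopropyl-1,3-dioxolan-2-yl)ethyl]-1-iodo-4,7-dimethylcyclohepta-1,4-diene | C2CC(C)=C[C@@H](O[Si](C)(C)C(C)(C)C)[C@@](C)([C@@H](O[Si](C)(C)C(C)(C)C)CC3(C(C)C)OCCO3)C=2I | intermediate
20 | (5S)-5-(tert-butyldimethylsilyloxy)-5-[(1R,7R)-7-(tert-butyldimethylsilyloxy)-2-iodo-1,5-dimethylcyclohepta-2,5-dien-1-yl]-2-methylpentan-3-one | C2CC(C)=C[C@@H](O[Si](C)(C)C(C)(C)C)[C@@](C)([C@@H](O[Si](C)(C)C(C)(C)C)CC(=O)C(C)C)C=2I | intermediate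
21 | alkenylchromium dichloride derived from 20 (chromium in place of iodine) | C2CC(C)=C[C@@H](O[Si](C)(C)C(C)(C)C)[C@@](C)([C@@H](O[Si](C)(C)C(C)(C)C)CC(=O)C(C)C)C=2[Cr](Cl)Cl | intermediate
22 | (1R,3S,3aR,4R)-3,4-bis(tert-butyldimethylsilyloxy)-1-isopropyl-3a,6-dimethyl-1,2,3,3a,4,7-hexahydroazulen-1-ol | C2CC(C)=C[C@@H](O[Si](C)(C)C(C)(C)C)[C@@]3(C)[C@@H](O[Si](C)(C)C(C)(C)C)C[C@@](O)(C(C)C)C3=2 | intermediate
23 | (1R,3S,3aR,4R,8R,8aS)-3,4-bis(tert-butyldimethylsilyloxy)-8,8a-epoxy-1-isopropyl-3a,6-dimethyl-1,2,3,3a,4,7,8,8a-octahydroazulen-1-ol | [C@@H]12CC(C)=C[C@@H](O[Si](C)(C)C(C)(C)C)[C@@]3(C)[C@@H](O[Si](C)(C)C(C)(C)C)C[C@@](O)(C(C)C)[C@@]13O2 | intermediate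
24 | (1R,3S,3aR,4R,8R,8aS)-3,4-bis(tert-butyldimethylsilyloxy)-1-isopropyl-3a,6-dimethyl-1,2,3,3a,4,7,8,8a-octahydroazulene-1,8-diol | O[C@@H]2CC(C)=C[C@@H](O[Si](C)(C)C(C)(C)C)[C@@]3(C)[C@@H](O[Si](C)(C)C(C)(C)C)C[C@@](O)(C(C)C)[C@H]23 | intermediate
25 | (1R,3S,3aR,4R,8aR)-3,4-bis(tert-butyldimethylsilyloxy)-1-hydroxy-1-isopropyl-3a,6-dimethyl-2,3,3a,4,7,8a-hexahydroazulen-8(1H)-one | O=C2CC(C)=C[C@@H](O[Si](C)(C)C(C)(C)C)[C@@]3(C)[C@@H](O[Si](C)(C)C(C)(C)C)C[C@@](O)(C(C)C)[C@H]23 | intermediate
26 | (1R,3S,3aR,4R,8S,8aS)-3,4-bis(tert-butyldimethylsilyloxy)-1-isopropyl-3a,6-dimethyl-1,2,3,3a,4,7,8,8a-octahydroazulene-1,8-diol | O[C@H]2CC(C)=C[C@@H](O[Si](C)(C)C(C)(C)C)[C@@]3(C)[C@@H](O[Si](C)(C)C(C)(C)C)C[C@@](O)(C(C)C)[C@H]23 | intermediate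
27 | 3,4-dimethoxybenzoyl chloride | COc1ccc(C(=O)Cl)cc1OC | starting material
28 | (1R,3S,3aR,4R,8S,8aS)-3,4-bis(tert-butyldimethylsilyloxy)-1-hydroxy-1-isopropyl-3a,6-dimethyl-1,2,3,3a,4,7,8,8a-octahydroazulen-8-yl 3,4-dimethoxybenzoate | COc1ccc(C(=O)O[C@H]2CC(C)=C[C@@H](O[Si](C)(C)C(C)(C)C)[C@@]3(C)[C@@H](O[Si](C)(C)C(C)(C)C)C[C@@](O)(C(C)C)[C@H]23)cc1OC | intermediate
29 | (1R,3S,3aR,4R,8S,8aS)-1,3,4-trihydroxy-1-isopropyl-3a,6-dimethyl-1,2,3,3a,4,7,8,8a-octahydroazulen-8-yl 3,4-dimethoxybenzoate | COc1ccc(C(=O)O[C@H]2CC(C)=C[C@@H](O)[C@@]3(C)[C@@H](O)C[C@@](O)(C(C)C)[C@H]23)cc1OC | intermediate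
30 | (1R,3S,3aR,4R,8S,8aS)-3,4-diacetoxy-1-hydroxy-1-isopropyl-3a,6-dimethyl-1,2,3,3a,4,7,8,8a-octahydroazulen-8-yl 3,4-dimethoxybenzoate (CNP0320758.1) | COc1ccc(C(=O)O[C@H]2CC(C)=C[C@@H](OC(C)=O)[C@@]3(C)[C@@H](OC(C)=O)C[C@@](O)(C(C)C)[C@H]23)cc1OC | target

## Step count and least certain steps

Total: 20 steps. Longest linear sequence: 18 steps (steps 3–20 from 4; equally steps 1, 2 and 5–20 from 1).

Step 13 (key step). Two processes are most likely to go wrong. The alkenylchromium may be protonated before it adds to the hindered isopropyl ketone, which would reduce the C–I bond. The facial selectivity at the ketone may also be poor if the half-chair with the pseudo-equatorial silyloxy group is not clearly preferred. In that case the chromium/nickel regime would be given up for halogen–lithium exchange. Iodide 20 would be treated with t-BuLi (2 equiv) in THF/Et2O/pentane at −100 °C, where iodine–lithium exchange outruns attack on the hindered ketone, to give the alkenyllithium F1. On warming to −78 °C this would close the ring in an anionic 5-exo addition through a tighter, colder transition state. The fallback sets out from 20 and comes back at 22.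

Step 5. C-acylation at the tetrasubstituted enolate carbon may be slow. The dianion would then be lost to proton transfer on warming, and the chelate that controls the enolate face could loosen. The fallback replaces acylation by aldol addition and adjusts the oxidation level afterwards. Ester 2 would be reduced with i-Bu2AlH at −78 °C to 2-(2-isopropyl-1,3-dioxolan-2-yl)acetaldehyde F2. Dianion 9 would add to it, with the same facial control at C3a, to give the diol methyl (2R,3R)-3-hydroxy-2-[1-hydroxy-2-(2-isopropyl-1,3-dioxolan-2-yl)ethyl]-2-methylpent-4-enoate F3 as a mixture at the new carbinol. The less hindered allylic hydroxyl would be silylated selectively (Et3SiCl, imidazole) to the mono-triethylsilyl ether F4. Dess–Martin oxidation would give the keto ester methyl (2S,3R)-2-[2-(2-isopropyl-1,3-dioxolan-2-yl)acetyl]-2-methyl-3-(triethylsilyloxy)pent-4-enoate F5, and HF·pyridine would return 10. The fallback sets out from 2 and 9 and comes back at 10.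

Step 11. Hydrazone formation at a ketone flanked by the quaternary carbon and two silyloxy-bearing arms may be slow, and over-iodination to a geminal diiodide may compete. The fallback forms the alkenyl electrophile from the enolate instead. Ketone 17 would be treated with KHMDS and PhNTf2 (enolisation is possible only toward C8) to give the alkenyl triflate ketal F6. PPTS in wet acetone would give the alkenyl triflate ketone F7. CrCl2 with catalytic NiCl2, which also activates alkenyl triflates, would close the ring. The fallback sets out from 17 and comes back at 22.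

Step 15. Hydrogen atom transfer may reach C8a from the α face and give the cis fusion. The tertiary radical may also be reduced further and expel the β-oxygen, returning the alkene. The fallback drops the epoxide and hydroborates 22 directly (BH3·THF, 0 °C; then NaOH/H2O2). Boron should add to C8 and hydrogen to C8a in a syn fashion from the β face, the α face being covered by the C1 borate, giving the C8 alkylborane F8 (drawn with the C1 hydroxyl free). Oxidation would give the β-alcohol. The risk moves to chemoselectivity against C5=C6. The fallback sets out from 22 and comes back at 26, bypassing 23–25.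

Step 17. Ligand exchange at the hindered tertiary hydroxyl may be slow, so that undirected reduction erodes the selectivity, or the β-hydroxy ketone may epimerise at C8a during the longer reaction time. The fallback inverts C8 by substitution instead of by redox. Alcohol 24 would be treated with 3,4-dimethoxybenzoic acid, PPh3 and diisopropyl azodicarboxylate (Mitsunobu reaction), which installs the veratrate with inversion and leaves the tertiary hydroxyl alone. The fallback sets out from 24 and comes back at 28; it makes no compound outside the list (F0).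

## Further compounds

F1 | step 13 | alkenyllithium derived from 20 (lithium in place of iodine) | C2CC(C)=C[C@@H](O[Si](C)(C)C(C)(C)C)[C@@](C)([C@@H](O[Si](C)(C)C(C)(C)C)CC(=O)C(C)C)C=2[Li]
F2 | step 5 | 2-(2-isopropyl-1,3-dioxolan-2-yl)acetaldehyde | O=CCC1(C(C)C)OCCO1
F3 | step 5 | methyl (2R,3R)-3-hydroxy-2-[1-hydroxy-2-(2-isopropyl-1,3-dioxolan-2-yl)ethyl]-2-methylpent-4-enoate, both epimers at the new carbinol | C=C[C@@H](O)[C@@](C(=O)OC)(C)C(O)CC1(C(C)C)OCCO1
F4 | step 5 | methyl (2R,3R)-2-[1-hydroxy-2-(2-isopropyl-1,3-dioxolan-2-yl)ethyl]-2-methyl-3-(triethylsilyloxy)pent-4-enoate | C=C[C@@H](O[Si](CC)(CC)CC)[C@@](C(=O)OC)(C)C(O)CC1(C(C)C)OCCO1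
F5 | step 5 | methyl (2S,3R)-2-[2-(2-isopropyl-1,3-dioxolan-2-yl)acetyl]-2-methyl-3-(triethylsilyloxy)pent-4-enoate | C=C[C@@H](O[Si](CC)(CC)CC)[C@@](C(=O)OC)(C)C(=O)CC1(C(C)C)OCCO1
F6 | step 11 | (6R,7R)-6-(tert-butyldimethylsilyloxy)-7-[(1S)-1-(tert-butyldimethylsilyloxy)-2-(2-isopropyl-1,3-dioxolan-2-yl)ethyl]-4,7-dimethylcyclohepta-1,4-dien-1-yl trifluoromethanesulfonate | C2CC(C)=C[C@@H](O[Si](C)(C)C(C)(C)C)[C@@](C)([C@@H](O[Si](C)(C)C(C)(C)C)CC3(C(C)C)OCCO3)C=2OS(=O)(=O)C(F)(F)F
F7 | step 11 | (6R,7R)-6-(tert-butyldimethylsilyloxy)-7-[(1S)-1-(tert-butyldimethylsilyloxy)-4-methyl-3-oxopentyl]-4,7-dimethylcyclohepta-1,4-dien-1-yl trifluoromethanesulfonate | C2CC(C)=C[C@@H](O[Si](C)(C)C(C)(C)C)[C@@](C)([C@@H](O[Si](C)(C)C(C)(C)C)CC(=O)C(C)C)C=2OS(=O)(=O)C(F)(F)F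
F8 | step 15 | C8 alkylborane from hydroboration of 22 (BH2 on the β face of C8, hydrogen on the β face of C8a) | B[C@H]2CC(C)=C[C@@H](O[Si](C)(C)C(C)(C)C)[C@@]3(C)[C@@H](O[Si](C)(C)C(C)(C)C)C[C@@](O)(C(C)C)[C@H]23
F0 | step 17 | none | none
A1 | alternative 1 | hydroazulenedione with C8=C8a alkene and C1 triethylsilyl ether | C1C(C)=CC(=O)[C@@]2(C)C(=O)C[C@@](O[Si](CC)(CC)CC)(C(C)C)C2=C1
A2 | alternative 1 | ten-membered enynedione, substrate of the gold-catalysed closure | CC1C(=O)C[C@@](O[Si](CC)(CC)CC)(C(C)C)C#CC/C(C)=C\C1=O
A3 | alternative 2 | ring-expanded hydroazulen-4-one (enone) | COc1ccc(C(=O)O[C@H]2CC(C)=CC(=O)[C@@]3(C)[C@@H](OC(C)=O)C[C@@](O[Si](C)(C)C)(C(C)C)[C@H]23)cc1OC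
A4 | alternative 2 | trimethylsilyl enol ether of the trans-fused hydrindanone | COc1ccc(C(=O)O[C@H]2CC(C)=C(O[Si](C)(C)C)[C@@]3(C)[C@@H](OC(C)=O)C[C@@](O[Si](C)(C)C)(C(C)C)[C@H]23)cc1OC
A5 | alternative 3 | cis-fused hydroazulene silyl enol ether with C8 vinylsilane | C[Si](C)(C)C2=C[C@H](C)C=C(O[Si](C)(C)C(C)(C)C)[C@@]3(C)[C@@H](OC(C)=O)C[C@@](O)(C(C)C)[C@@H]23
A6 | alternative 3 | siloxy vinylcyclopropane fused to the cyclopentane (drawn with the propenyl group exo) | C/C=C/[C@]1(O[Si](C)(C)C(C)(C)C)[C@@]2(C)[C@@H](OC(C)=O)C[C@@](O)(C(C)C)[C@@H]12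
A7 | alternative 3 | ethynyltrimethylsilane | C#C[Si](C)(C)C
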